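| flask | left-handed substrate | right-handed substrate | partner | free catalyst | remark | time |
|---|---|---|---|---|---|---|
| south-east | 0.025 M | 0.025 M | 0.80 equiv | 0.56 mol% | run made earlier |  |
| south | 0.10 M | 0.10 M | 0.80 equiv | 0.56 mol% | run made earlier |  |
| west | 0.050 M | 0.050 M | 0.80 equiv | 1.1 mol% | run made earlier |  |
| flask | 0.050 M | 0.050 M | 0.800 equiv | 0.56 mol% |  | 8.0 h |

- south-east (time / h: left-handed product / %, right-handed product / %): 0.833: 11, 1; 1.50: 16, 4; 2.50: 22, 5; 3.00: 18, 4; 4.00: 24, 3; 5.00: 26, 6
- south (time / h: left-handed product / %, right-handed product / %): 0.833: 25, 5; 1.50: 34, 3; 2.50: 34, 3; 3.00: 31, 6; 4.00: 32, 8; 5.00: 26, 5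
- west (time / h: left-handed product / %, right-handed product / %): 1.00: 25, 6; 2.00: 34, 9; 3.00: 28, 5; 4.00: 35, 6; 5.00: 32, 9

(readings scatter by 2 percentage points)

- free catalyst is single-handed; left-handed substrate and right-handed substrate are mirror images of each other, charged as a racemate, each of them at the stated concentration
- an excess is the difference of the two amounts in percent of their sum
- an excess is below zero if the other one leads

- excess of left-handed product over right-handed product in the product at 25 min
- excess of left-handed product over right-handed product in the product at 8.0 h
- part of the left-handed substrate and right-handed substrate charged together that has reacted at 8.0 h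

In a one-step world each partner turns one substrate of either hand into one product, so conversion ends where the partner ends. The quantity to carry is the partner ceiling, the partner charged over both substrates charged together, 40.0 % in this flask. Turned round, the substrates could give out first if c(partner) reached 0.100 M, but the flask holds 0.0400 M, which makes the partner the limiting reagent in this picture. The west run, with the same equivalents, reads a mean total of 39.5 % from 2.00 h on, a scattered reading close to the 40.0 % that its own charges allow. The reckoning here therefore puts the flask at or somewhat under 40.0 % at 8.0 h, and the ceiling says nothing about the excess.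

The forecast gives 68 %, 64 % and 38 %, and of the stall it says: “That looks like an equilibrium or inhibition limit”.

The flask gives 65.7 %, 71.0 % and 33.9 %, so the forecast's late excess lies 7 percentage points low.

    free catalyst + left-handed substrate ⇌ catalyst intermediate A (K = 290 L mol⁻¹, k = 5030 L mol⁻¹ h⁻¹)
    free catalyst + right-handed substrate ⇌ catalyst intermediate B (K = 20.2 L mol⁻¹, k = 1470 L mol⁻¹ h⁻¹)
    partner + catalyst intermediate A → free catalyst + left-handed product (k = 7850 L mol⁻¹ h⁻¹)
    partner + catalyst intermediate B → free catalyst + right-handed product (k = 3680 L mol⁻¹ h⁻¹)
    left-handed substrate ⇌ right-handed substrate (k = 0.591 h⁻¹)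
    partner → decomposed reagent (k = 0.198 h⁻¹)
    2 partner → homo dimer (k = 0.598 L mol⁻¹ h⁻¹)

In this flask, half of the turnover to left-handed product is done by 0.595 h, earlier than the 3.5 h half-life of the partner by decomposition alone. At 8.0 h the partner stands at 0 % of its charge while 66 % of the left-handed substrate remains, 0.00567 M of decomposed reagent and 3.68 × 10⁻⁴ M of homo dimer stand in the flask, and conversion stands 6.1 points under the ceiling. With 0.480 equiv of partner the ceiling falls to 24.0 %, and that flask reaches 21.1 %.

The readings are simulated from invented constants.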